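**Retrosynthetic overview**

- Numbering (germacrane): C1 is the enol-ether carbon and C2H=/C3H2 are the other two carbons of the dihydrofuran. C4 is the O-bearing quaternary carbon, C5=C6 the ylidene bond, C7/C11/C12 the butenolide, C8 the ester carbinol, C10 the tertiary carbinol and C13 the CH2OAc carbon.
- Enabling feature: in the dihydrofuran ring (O, C1–C4) both carbons next to oxygen are latent carbonyl carbons. C1 (enol ether) is a ketone, and C4 (tertiary carbinol) is a methyl ketone plus a C-nucleophile. They are bridged only by the unsubstituted C2–C3 unit, so an acetylene dianion can stitch C1 to C4.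
- Disconnections: C1=C2 goes back to the 1,4-epoxy hemiketal and then to the C1 ketone plus C4–OH. C5=C6 comes from an intramolecular HWE reaction. C1–C2 and C3–C4 come from Weinreb amide 9, HC≡CMgBr and ketone 12.
- Ring order: furan (bought), then a temporary γ-lactone (opened again), then the butenolide (from the furan), then the ten-membered carbocycle, then the dihydrofuran last.
- Stereochemistry: C8 is set by catalysis. C10 is relayed from C8 on the lactone. C4 is relayed from a bought dioxolane stereocentre (C5), which is later sacrificed.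

Key step: step 7

Assumption: the addition to ketone 12 in step 7 follows the Cram-chelate model. If the polar Felkin–Anh mode dominated, the (4S)-enantiomer of ester 10 would be bought instead.

**Step 1**
Reactants: 1 furan-3,4-diyldimethanol
Product: 2 [4-(tert-butyldiphenylsilyloxymethyl)furan-3-yl]methanol
Conditions: NaH (1.0 equiv), THF, 0 °C; TBDPSCl (1.0 equiv), rt
Reagents that add atoms: tert-butyl(chloro)diphenylsilane, CC(C)(C)[Si](Cl)(c1ccccc1)c1ccccc1
Why: Monosilylation of a symmetrical diol through its sparingly soluble monosodium alkoxide (O-silylation) should stop after one silyl group, and no stereocentre is involved.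

**Step 2**
Reactants: 2 [4-(tert-butyldiphenylsilyloxymethyl)furan-3-yl]methanol; 3 methyl 2-{[(tert-butoxycarbonyl)oxy]methyl}prop-2-enoate
Product: 5 (5R)-3-methylidene-5-[4-(TBDPSOCH2)furan-3-yl]oxolan-2-one, via hydroxy ester 4 (not isolated)
Conditions: [Ir(cod)Cl]2 (cat.), chiral bisphosphine (enantiomer giving 8R), 4-Cl-3-NO2-C6H3CO2H (cat.), Cs2CO3 (cat.), THF, 70 °C; then PPTS (cat.), rt
Reagents that add atoms: none
Why: Iridium-catalysed transfer-hydrogenative carbonyl 2-(alkoxycarbonyl)allylation: the furylic alcohol is dehydrogenated to the aldehyde, the π-allyliridium formed from carbonate 3 adds through a closed chair transition state in which the chiral bisphosphine sets C8 as R, and hydroxy ester 4 lactonises.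

**Step 3**
Reactants: 5 (5R)-3-methylidene-5-[4-(TBDPSOCH2)furan-3-yl]oxolan-2-one
Product: 7 (3S,5R)-3-hydroxy-3-methyl-5-[4-(TBDPSOCH2)furan-3-yl]oxolan-2-one (OH trans to furyl), via hydroperoxide 6 (not isolated)
Conditions: Mn(dpm)3 (cat.), PhSiH3, O2 (1 atm), iPrOH/CH2Cl2, 0 °C; then P(OEt)3
Reagents that add atoms: dioxygen, O=O
Why: Mukaiyama hydration (Mn-hydride hydrogen-atom transfer, O2 trapping, phosphite reduction): H adds to the CH2 terminus, and the planar tertiary α-acyl radical at C10 is trapped by O2 on the lactone face opposite the C8 furyl group, which puts OH trans to the furyl (10S).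

**Step 4**
Reactants: 7 (3S,5R)-3-hydroxy-3-methyl-5-[4-(TBDPSOCH2)furan-3-yl]oxolan-2-one
Product: 8 (2S,4R)-2,4-dihydroxy-N-methoxy-N,2-dimethyl-4-[4-(TBDPSOCH2)furan-3-yl]butanamide
Conditions: MeNH(OMe)·HCl, iPrMgCl, THF, −20 → 0 °C
Reagents that add atoms: N,O-dimethylhydroxylamine hydrochloride, CNOC.Cl
Why: Aminolysis of a γ-lactone with the chloromagnesium amide of N,O-dimethylhydroxylamine (Weinreb amide synthesis) opens the temporary ring without touching C8 or C10.

**Step 5**
Reactants: 8 (2S,4R)-dihydroxy Weinreb amide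
Product: 9 (2S,4R)-2,4-bis(tert-butyldimethylsilyloxy)-N-methoxy-N,2-dimethyl-4-[4-(TBDPSOCH2)furan-3-yl]butanamide
Conditions: TBSOTf (3 equiv), 2,6-lutidine, CH2Cl2, 0 °C → rt
Reagents that add atoms: tert-butyldimethylsilyl triflate, CC(C)(C)[Si](C)(C)OS(=O)(=O)C(F)(F)F
Why: Silyl triflate/lutidine O-silylation is strong enough for the tertiary C10 hydroxyl, blocks relactonisation and leaves an amide without α-hydrogen.

**Step 6**
Reactants: 10 methyl (4R)-2,2-dimethyl-1,3-dioxolane-4-carboxylate
Product: 12 1-[(4R)-2,2-dimethyl-1,3-dioxolan-4-yl]ethan-1-one, via Weinreb amide 11 (not isolated)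
Conditions: MeNH(OMe)·HCl, iPrMgCl, THF, −20 °C; then MeMgBr, 0 °C
Reagents that add atoms: methylmagnesium bromide, C[Mg]Br; N,O-dimethylhydroxylamine hydrochloride (held only in 11), CNOC.Cl
Why: One-flask ester → Weinreb amide → methyl ketone sequence; the chelated tetrahedral adduct prevents over-addition and the low temperature keeps the α-alkoxy stereocentre C5 intact.

**Step 7**
Reactants: 12 1-[(4R)-2,2-dimethyl-1,3-dioxolan-4-yl]ethan-1-one; 13 ethynylmagnesium bromide; 9 bis-TBS Weinreb amide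
Product: 15 (1R,3S,7R)-1,3-bis(TBSO)-7-[(4R)-2,2-dimethyl-1,3-dioxolan-4-yl]-7-hydroxy-3-methyl-1-[4-(TBDPSOCH2)furan-3-yl]oct-5-yn-4-one, via propargylic alkoxide 14 (not isolated)
Conditions: 13, MgBr2·OEt2, Et2O/CH2Cl2/THF, −78 °C, add 12; then EtMgBr, 40 °C; then 9, 0 → 40 °C; aq NH4Cl
Reagents that add atoms: none
Why: Ethynylmagnesium bromide adds to the MgBr2-chelated α-alkoxy methyl ketone 12 (C3–C4), EtMgBr then turns the terminal C–H of alkoxide 14 into the alkynyl Grignard, and this acylates Weinreb amide 9 (C1–C2), whose five-membered N-methoxy chelate holds the tetrahedral adduct until the quench, so one flask stitches both halves with a C2 dianion and completes the whole C15 backbone. The closest known reaction types are the chelation-controlled alkynylation of α-alkoxy ketones and the ynone synthesis from alkynyl metals and Weinreb amides, run here as a sequential three-component linchpin coupling. No ring is closed in this step, and the alkyne is a higher oxidation level of C2–C3 that step 9 removes. The new stereocentre C4 is controlled by the Cram chelate between the ketone oxygen and the C5 dioxolane oxygen: the nucleophile enters past C5–H, opposite the CH2O arm on C5, which gives 4R from the (R)-dioxolane. The step needs ketone-before-amide chemoselectivity and a single acylation, which the order of addition, the lack of α-hydrogen at C10 of 9 and the stable chelated adduct secure, and since no carbanion ever sits next to the C10 or C8 silyloxy groups, no β-elimination can start.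

**Step 8**
Reactants: 15 hydroxy ynone
Product: 16 C4-O-triethylsilyl ether of 15
Conditions: TESOTf, 2,6-lutidine, CH2Cl2, −78 → 0 °C
Reagents that add atoms: triethylsilyl triflate, CC[Si](CC)(CC)OS(=O)(=O)C(F)(F)F
Why: Silyl triflate O-silylation of the tertiary propargylic alcohol masks C4–OH so that the later glycol cleavage cannot cut C4–C5 and no premature ketalisation occurs.

**Step 9**
Reactants: 16 silylated ynone
Product: 17 (1R,3S,7R)-1,3-bis(TBSO)-7-[(4R)-dioxolan-4-yl]-3-methyl-7-(TESO)-1-[4-(TBDPSOCH2)furan-3-yl]octan-4-one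
Conditions: H2 (1 atm), 10 % Pd/C, EtOAc, rt
Reagents that add atoms: none
Why: Heterogeneous catalytic hydrogenation saturates the electron-poor ynone to the C2–C3 ethano bridge, while the furan, the silyl ethers and the acetonide are inert at 1 atm.

**Step 10**
Reactants: 17 furyl ketone
Product: 18 5-hydroxybutenolide (C12 = lactone C=O, C6 = hemiacetal carbon, C6 epimers)
Conditions: O2, hν, rose bengal (cat.), iPr2NEt, CH2Cl2, −78 °C → rt
Reagents that add atoms: dioxygen, O=O
Why: Singlet-oxygen [4+2] cycloaddition to the furan followed by Kornblum–DeLaMare-type fragmentation: the hindered amine removes the less shielded C12–H of the endoperoxide, so C12 becomes the lactone carbonyl and C6 the hemiacetal carbon (the C6 epimers are inconsequential).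

**Step 11**
Reactants: 18 5-hydroxybutenolide
Product: 19 dimethyl (5-oxo-2,5-dihydrofuran-2-yl)phosphonate (P on C6)
Conditions: HP(O)(OMe)2, Et3N (cat.), CH2Cl2, rt; citric acid work-up
Reagents that add atoms: dimethyl phosphite, CO[PH](=O)OC
Why: Pudovik addition of dimethyl phosphite to the ring-opened 4-oxo-2-enoic acid tautomer and relactonisation, the reaction type used for phthalide-3-phosphonates, while the hindered C1 ketone stays untouched.

**Step 12**
Reactants: 19 butenolide phosphonate
Product: 20 C5 aldehyde (4R)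
Conditions: H5IO6, EtOAc, 0 °C → rt
Reagents that add atoms: none
Why: Periodic acid hydrolyses the terminal acetonide and cleaves the liberated 1,2-diol in one pot (Malaprade cleavage), sacrificing the auxiliary stereocentre C5 to give the non-enolisable C5 aldehyde.

**Step 13**
Reactants: 20 aldehyde phosphonate
Product: 21 (4R,5E,8R,10S)-8,10-bis(TBSO)-4-(TESO)-13-(TBDPSO)-1-oxogermacra-5,7(11)-dien-12,6-olide
Conditions: LiCl, DBU, MeCN (1 mM, slow addition), rt
Reagents that add atoms: none
Why: Intramolecular Horner–Wadsworth–Emmons olefination under Masamune–Roush conditions at high dilution closes the ten-membered carbocycle at C5=C6 and should give the ylidene isomer with C4 syn to C7, because the tether C8–C9–C10–C1–C2–C3 spans that side of the butenolide.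

**Step 14**
Reactants: 21 macrocyclic keto butenolide
Product: 22 (4R,5E,8R,10S)-1,4-epoxy-1,8,10,13-tetrahydroxygermacra-5,7(11)-dien-12,6-olide (C1 epimers equilibrate)
Conditions: HF·pyridine, pyridine, THF, 0 °C → rt
Reagents that add atoms: none
Why: Desilylation with buffered HF·pyridine frees all four hydroxyls, and C4–OH adds transannularly to the C1 ketone (5-exo-trig) to give the 1,4-epoxy hemiketal, whose C1 configuration equilibrates and is erased in step 17.

**Step 15**
Reactants: 22 hemiketal tetraol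
Product: 23 13-O-acetate of 22
Conditions: Ac2O (1.1 equiv), 2,4,6-collidine, CH2Cl2, −20 °C
Reagents that add atoms: acetic anhydride, CC(=O)OC(C)=O
Why: Kinetic acylation: the primary allylic C13 hydroxyl is acetylated faster than the secondary C8–OH and the two tertiary hydroxyls.

**Step 16**
Reactants: 23 13-acetate
Product: 24 8-O-methacrylate 13-O-acetate hemiketal
Conditions: methacrylic anhydride, Et3N, DMAP (cat.), CH2Cl2, 0 °C → rt
Reagents that add atoms: methacrylic anhydride, C=C(C)C(=O)OC(=O)C(C)=C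
Why: DMAP-catalysed acylation esterifies the only remaining secondary hydroxyl, the tertiary C10–OH and the hemiketal C1–OH being too hindered.

**Step 17**
Reactants: 24 hemiketal diester
Product: 25 target CNP0394509.1
Conditions: MsCl, Et3N, CH2Cl2, −20 → 0 °C
Reagents that add atoms: none
Why: Sulfonylation–elimination of a hemiketal (the lactol-to-glycal reaction type): the anomeric C1–OH is the most easily ionised hydroxyl, the oxocarbenium ion can lose a proton only from C2 because C10 is quaternary, and the C1=C2 enol ether results.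

**Compound list**

1 | furan-3,4-diyldimethanol | OCc1cocc1CO | starting material
2 | [4-(tert-butyldiphenylsilyloxymethyl)furan-3-yl]methanol | OCc1cocc1CO[Si](C(C)(C)C)(c1ccccc1)c1ccccc1 | intermediate
3 | methyl 2-{[(tert-butoxycarbonyl)oxy]methyl}prop-2-enoate | C=C(COC(=O)OC(C)(C)C)C(=O)OC | starting material
4 | methyl (4R)-4-hydroxy-2-methylidene-4-[4-(TBDPSOCH2)furan-3-yl]butanoate | C=C(C[C@@H](O)c1cocc1CO[Si](C(C)(C)C)(c1ccccc1)c1ccccc1)C(=O)OC | intermediate
5 | (5R)-3-methylidene-5-[4-(TBDPSOCH2)furan-3-yl]oxolan-2-one | C=C1C[C@H](c2cocc2CO[Si](C(C)(C)C)(c2ccccc2)c2ccccc2)OC1=O | intermediate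
6 | (3S,5R)-3-hydroperoxy-3-methyl-5-[4-(TBDPSOCH2)furan-3-yl]oxolan-2-one | C[C@]1(OO)C[C@H](c2cocc2CO[Si](C(C)(C)C)(c2ccccc2)c2ccccc2)OC1=O | intermediate
7 | (3S,5R)-3-hydroxy-3-methyl-5-[4-(TBDPSOCH2)furan-3-yl]oxolan-2-one | C[C@]1(O)C[C@H](c2cocc2CO[Si](C(C)(C)C)(c2ccccc2)c2ccccc2)OC1=O | intermediate
8 | (2S,4R)-2,4-dihydroxy-N-methoxy-N,2-dimethyl-4-[4-(TBDPSOCH2)furan-3-yl]butanamide | CON(C)C(=O)[C@@](C)(O)C[C@@H](O)c1cocc1CO[Si](C(C)(C)C)(c1ccccc1)c1ccccc1 | intermediate
9 | (2S,4R)-2,4-bis(TBSO)-N-methoxy-N,2-dimethyl-4-[4-(TBDPSOCH2)furan-3-yl]butanamide | CON(C)C(=O)[C@@](C)(O[Si](C)(C)C(C)(C)C)C[C@@H](O[Si](C)(C)C(C)(C)C)c1cocc1CO[Si](C(C)(C)C)(c1ccccc1)c1ccccc1 | intermediate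
10 | methyl (4R)-2,2-dimethyl-1,3-dioxolane-4-carboxylate | COC(=O)[C@H]1COC(C)(C)O1 | starting material
11 | (4R)-N-methoxy-N,2,2-trimethyl-1,3-dioxolane-4-carboxamide | CON(C)C(=O)[C@H]1COC(C)(C)O1 | intermediate
12 | 1-[(4R)-2,2-dimethyl-1,3-dioxolan-4-yl]ethan-1-one | CC(=O)[C@H]1COC(C)(C)O1 | intermediate
13 | ethynylmagnesium bromide | C#C[Mg]Br | starting material
14 | (2R)-2-[(4R)-2,2-dimethyl-1,3-dioxolan-4-yl]but-3-yn-2-ol (present as its bromomagnesium alkoxide, then alkoxide/acetylide) | C#C[C@@](C)(O)[C@H]1COC(C)(C)O1 | intermediate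
15 | (1R,3S,7R)-hydroxy ynone (C4R, C5R, C8R, C10S) | C[C@@](O)(C#CC(=O)[C@@](C)(O[Si](C)(C)C(C)(C)C)C[C@@H](O[Si](C)(C)C(C)(C)C)c1cocc1CO[Si](C(C)(C)C)(c1ccccc1)c1ccccc1)[C@H]1COC(C)(C)O1 | intermediate
16 | C4-O-TES ynone | C[C@@](O[Si](CC)(CC)CC)(C#CC(=O)[C@@](C)(O[Si](C)(C)C(C)(C)C)C[C@@H](O[Si](C)(C)C(C)(C)C)c1cocc1CO[Si](C(C)(C)C)(c1ccccc1)c1ccccc1)[C@H]1COC(C)(C)O1 | intermediate
17 | saturated furyl ketone | C[C@@](O[Si](CC)(CC)CC)(CCC(=O)[C@@](C)(O[Si](C)(C)C(C)(C)C)C[C@@H](O[Si](C)(C)C(C)(C)C)c1cocc1CO[Si](C(C)(C)C)(c1ccccc1)c1ccccc1)[C@H]1COC(C)(C)O1 | intermediate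
18 | 5-hydroxybutenolide (C6 epimers) | C[C@@](O[Si](CC)(CC)CC)(CCC(=O)[C@@](C)(O[Si](C)(C)C(C)(C)C)C[C@@H](O[Si](C)(C)C(C)(C)C)C1=C(CO[Si](C(C)(C)C)(c2ccccc2)c2ccccc2)C(=O)OC1O)[C@H]1COC(C)(C)O1 | intermediate
19 | butenolide C6-phosphonate (C6 epimers) | C[C@@](O[Si](CC)(CC)CC)(CCC(=O)[C@@](C)(O[Si](C)(C)C(C)(C)C)C[C@@H](O[Si](C)(C)C(C)(C)C)C1=C(CO[Si](C(C)(C)C)(c2ccccc2)c2ccccc2)C(=O)OC1P(=O)(OC)OC)[C@H]1COC(C)(C)O1 | intermediate
20 | C5 aldehyde phosphonate | C[C@@](O[Si](CC)(CC)CC)(CCC(=O)[C@@](C)(O[Si](C)(C)C(C)(C)C)C[C@@H](O[Si](C)(C)C(C)(C)C)C1=C(CO[Si](C(C)(C)C)(c2ccccc2)c2ccccc2)C(=O)OC1P(=O)(OC)OC)C=O | intermediate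
21 | (4R,5E,8R,10S)-macrocyclic keto ylidene-butenolide | C[C@@]1(O[Si](CC)(CC)CC)CCC(=O)[C@@](C)(O[Si](C)(C)C(C)(C)C)C[C@@H](O[Si](C)(C)C(C)(C)C)C2=C(CO[Si](C(C)(C)C)(c3ccccc3)c3ccccc3)C(=O)O/C2=C/1 | intermediate
22 | 1,4-epoxy hemiketal tetraol (C1 epimers equilibrate) | C[C@]12CCC(O)(O1)[C@@](C)(O)C[C@@H](O)C1=C(CO)C(=O)O/C1=C/2 | intermediate
23 | 13-O-acetate | C[C@]12CCC(O)(O1)[C@@](C)(O)C[C@@H](O)C1=C(COC(C)=O)C(=O)O/C1=C/2 | intermediate
24 | 8-O-methacrylate 13-O-acetate hemiketal | C[C@]12CCC(O)(O1)[C@@](C)(O)C[C@@H](OC(=O)C(C)=C)C1=C(COC(C)=O)C(=O)O/C1=C/2 | intermediate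
25 | CNP0394509.1 | C=C(C)C(=O)O[C@@H]1C[C@](C)(O)C2=CC[C@](C)(/C=C3/OC(=O)C(COC(C)=O)=C31)O2 | target

**Step count**

Total step count: 17. Longest linear sequence: 16 (steps 1–5 and 7–17).

**Steps most likely to fail**

1. **Step 13 (macrocyclic HWE).** What may go wrong:
   - oligomerisation instead of ring closure;
   - closure to the ylidene isomer with C4 anti to C7;
   - β-elimination of the C13 silyloxy group from the phosphonate anion.

   The fallback sets out from 18 and returns at 21. Ionic reduction of the pseudo-acid (Et3SiH, BF3·OEt2, −78 °C) gives the γ-unsubstituted butenolide F1. Periodic acid then gives the keto aldehyde F2. TBSOTf/iPr2NEt at high dilution forms the 2-silyloxyfuran in situ and closes the ring at the C5–C6 single-bond level by an intramolecular vinylogous Mukaiyama aldol reaction, giving the silylated aldol F3. DBU then expels the C5 silyloxy group (E1cB) inside the ring to give 21.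

2. **Step 17 (hemiketal dehydration).** What may go wrong:
   - competing sulfonylation or ionisation at the tertiary C10 hydroxyl;
   - loss of the allylic C13 acetate under the amine base;
   - rehydration of the enol ether on work-up.

   The fallback sets out from 24 and returns at 25. Acid-catalysed exchange with thiophenol (cat. BF3·OEt2, −40 °C) gives the C1 phenylthio ketal F4. mCPBA at −78 °C gives the sulfoxide F5. Neutral thermal syn-elimination (toluene, 80 °C, CaCO3) can take a hydrogen only from C2 and gives 25.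

3. **Step 10 (photooxygenation).** What may go wrong:
   - poor discrimination between the two furan α-C–H bonds in the base-induced endoperoxide fragmentation, which would give the regioisomeric lactone;
   - over-oxidation.

   The fallback sets out from 17 and returns at 18. Oxidative furan opening (NBS, NaHCO3, aqueous acetone, −20 °C) gives the (Z)-enedial F6. One equivalent of NaClO2 (Pinnick conditions) then oxidises the less hindered C12 aldehyde, and the resulting 4-oxo-2-enoic acid closes to 18.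

**Further compounds**

F1 | step 13 | γ-unsubstituted butenolide (C6H2) with acetonide | C[C@@](O[Si](CC)(CC)CC)(CCC(=O)[C@@](C)(O[Si](C)(C)C(C)(C)C)C[C@@H](O[Si](C)(C)C(C)(C)C)C1=C(CO[Si](C(C)(C)C)(c2ccccc2)c2ccccc2)C(=O)OC1)[C@H]1COC(C)(C)O1
F2 | step 13 | butenolide C5 aldehyde | C[C@@](O[Si](CC)(CC)CC)(CCC(=O)[C@@](C)(O[Si](C)(C)C(C)(C)C)C[C@@H](O[Si](C)(C)C(C)(C)C)C1=C(CO[Si](C(C)(C)C)(c2ccccc2)c2ccccc2)C(=O)OC1)C=O
F3 | step 13 | macrocyclic C5-O-TBS vinylogous aldol (C5, C6 epimers) | C[C@@]1(O[Si](CC)(CC)CC)CCC(=O)[C@@](C)(O[Si](C)(C)C(C)(C)C)C[C@@H](O[Si](C)(C)C(C)(C)C)C2=C(CO[Si](C(C)(C)C)(c3ccccc3)c3ccccc3)C(=O)OC2C1O[Si](C)(C)C(C)(C)C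
F4 | step 17 | C1 phenylthio ketal | C[C@]12CCC(Sc3ccccc3)(O1)[C@@](C)(O)C[C@@H](OC(=O)C(C)=C)C1=C(COC(C)=O)C(=O)O/C1=C/2
F5 | step 17 | C1 phenylsulfinyl ketal | C[C@]12CCC(S(=O)c3ccccc3)(O1)[C@@](C)(O)C[C@@H](OC(=O)C(C)=C)C1=C(COC(C)=O)C(=O)O/C1=C/2
F6 | step 10 | (Z)-enedial from furan opening | C[C@@](O[Si](CC)(CC)CC)(CCC(=O)[C@@](C)(O[Si](C)(C)C(C)(C)C)C[C@@H](O[Si](C)(C)C(C)(C)C)/C(C=O)=C(C=O)\CO[Si](C(C)(C)C)(c1ccccc1)c1ccccc1)[C@H]1COC(C)(C)O1
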